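**Retrosynthetic overview**

1. Target ⇐ bis-silyl macrocycle (desilylation) ⇐ acyclic iodo-alkene by intramolecular Pd-catalysed B-alkyl Suzuki–Miyaura coupling (C3–C4 bond); the ten-membered ring is closed last.
2. Acyclic iodo-alkene ⇐ methacryloyl chloride + secondary alcohol ⇐ aldehyde fragment + (bromomethyl)butenolide fragment by chromium-catalysed γ-allylation (C7–C8 bond, sets C7 and C8, creates the α-methylene lactone).
3. Butenolide fragment ⇐ acrolein + methyl propiolate + 2-(bromomethyl)acrylic acid: asymmetric alkynylation (C6), syn-hydrostannation/iodination/lactonisation (a transient 6,15-butenolide that fixes the C4=C5 geometry and is opened again), esterification, ring-closing metathesis.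
4. Aldehyde fragment ⇐ methyl 4-oxobutanoate + allyltrimethylsilane by organocatalytic α-allylation (C10), then reduction, silylation, reduction, oxidation.
5. Ring order: transient butenolide (opened) → 6,12-butenolide by metathesis → α-methylene-γ-butyrolactone in the fragment coupling → ten-membered carbocycle.

**Assumptions**

- The target is taken exactly as drawn, (3aS,4R,6R,10Z,11aS) in cyclodeca[b]furan numbering. Labels C1–C15 are germacrane positions: C4=C5 ring alkene, C6 lactone carbinol, C7 ring-fusion CH, C8 ester carbinol, C10 the CH bearing C14H2OH, C11=C13 exocyclic methylene, C12 lactone carbonyl, C15H2OH on C4.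
- The enantiomers named for the chiral catalyst of step 1 and the chiral ligand of step 6 are those expected to give the (R) products shown; if the sense of induction proves opposite, the antipode is used.
- TBS = tert-butyldimethylsilyl.

**Route**

Step 1
Reactants: 1 methyl 4-oxobutanoate; 2 allyltrimethylsilane
Product: 3 methyl (R)-3-formylhex-5-enoate
Conditions: (2R,5R)-5-benzyl-2-tert-butyl-3-methylimidazolidin-4-one trifluoroacetate (20 mol%), (NH4)2Ce(NO3)6 (2 equiv), NaHCO3 (2 equiv), H2O (2 equiv), DME, −20 °C, 24 h; used crude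
Reagents that add atoms: none
Why: Organocatalytic SOMO α-allylation, in which the enamine of 1 is oxidised by tetravalent cerium to a radical cation that adds the allylsilane on the face left open by the catalyst, setting C10 as (R) (about 90% ee expected).

Step 2
Reactants: 3 methyl (R)-3-formylhex-5-enoate
Product: 4 methyl (R)-3-(hydroxymethyl)hex-5-enoate
Conditions: NaBH4 (0.5 equiv), MeOH, −20 °C, 30 min; pH 7 buffer, cold extraction, used at once
Reagents that add atoms: none
Why: Chemoselective borohydride reduction of the aldehyde beside the methyl ester removes the epimerisable α-formyl centre, so C10 is configurationally fixed from here on.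

Step 3
Reactants: 4 methyl (R)-3-(hydroxymethyl)hex-5-enoate
Product: 5 methyl (R)-3-[(tert-butyldimethylsilyloxy)methyl]hex-5-enoate
Conditions: TBSCl (1.2 equiv), imidazole (2.5 equiv), CH2Cl2, 0 °C → rt
Reagents that add atoms: tert-butyldimethylsilyl chloride, CC(C)(C)[Si](C)(C)Cl
Why: Standard silylation of the primary alcohol protects C14–OH and prevents lactonisation onto the ester.

Step 4
Reactants: 5 methyl (R)-3-[(tert-butyldimethylsilyloxy)methyl]hex-5-enoate
Product: 6 (R)-3-[(tert-butyldimethylsilyloxy)methyl]hex-5-en-1-ol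
Conditions: i-Bu2AlH (2.5 equiv), CH2Cl2, −78 → 0 °C; aq. KNaC4H4O6
Reagents that add atoms: none
Why: Hydride reduction of the ester to the primary alcohol, with the silyl ether and the alkene inert.

Step 5
Reactants: 6 (R)-3-[(tert-butyldimethylsilyloxy)methyl]hex-5-en-1-ol
Product: 7 (R)-3-[(tert-butyldimethylsilyloxy)methyl]hex-5-enal
Conditions: Dess–Martin periodinane (1.2 equiv), CH2Cl2, 0 °C → rt
Reagents that add atoms: none
Why: Dess–Martin oxidation gives the aldehyde under non-basic conditions, and C10 is β to the carbonyl so it cannot epimerise.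

Step 6
Reactants: 8 acrolein; 9 methyl propiolate
Product: 11 methyl (R)-4-hydroxyhex-5-en-2-ynoate, via methylzinc alkynide 10 (not isolated)
Conditions: 9 (3 equiv), Me2Zn (3 equiv), (S,S)-ProPhenol [2,6-bis{[(2S)-2-(hydroxydiphenylmethyl)pyrrolidin-1-yl]methyl}-4-methylphenol] (10 mol%), Ph3P=O (20 mol%), toluene, 0 °C, 1 h; then 8 (1 equiv), 4 °C, 36 h; aq. NH4Cl
Reagents that add atoms: dimethylzinc, C[Zn]C (its zinc and methyl stay only in 10)
Why: Catalytic enantioselective alkynylation of an enal (Trost ProPhenol type), in which the dinuclear zinc complex delivers the alkynyl group to one carbonyl face in a 1,2-addition and sets C6 as (R).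

Step 7
Reactants: 11 methyl (R)-4-hydroxyhex-5-en-2-ynoate
Product: 14 (R)-3-iodo-5-vinylfuran-2(5H)-one, via stannyl dienoate 12 (not isolated), via iodo dienoate 13 (not isolated)
Conditions: Bu3SnH (1.1 equiv), Pd(PPh3)2Cl2 (2 mol%), THF, 0 °C; I2 (1.15 equiv), CH2Cl2, 0 °C; TsOH·H2O (5 mol%), rt
Reagents that add atoms: tributyltin hydride, CCCC[SnH](CCCC)CCCC (its tin stays only in 12); iodine, [I][I]
Why: Palladium-catalysed syn-hydrostannation of the ynoate (tin α to the ester, H at C5), iododestannylation with retention and acid-catalysed lactonisation of the cis hydroxy ester, which locks C15 cis to C6 and iodine trans to C6 as needed for the C4=C5 bond.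

Step 8
Reactants: 14 (R)-3-iodo-5-vinylfuran-2(5H)-one
Product: 15 (2E,4R)-2-iodohexa-2,5-diene-1,4-diol
Conditions: i-Bu2AlH (3.5 equiv), CH2Cl2, −78 → 0 °C; aq. KNaC4H4O6
Reagents that add atoms: none
Why: 1,2-Reduction of the butenolide through the lactol to the ene-diol, which keeps the alkene geometry and leaves the vinyl iodide untouched at low temperature.

Step 9
Reactants: 15 (2E,4R)-2-iodohexa-2,5-diene-1,4-diol
Product: 16 (3R,4E)-6-(tert-butyldimethylsilyloxy)-5-iodohexa-1,4-dien-3-ol
Conditions: TBSCl (1.05 equiv), imidazole (2 equiv), CH2Cl2, −20 °C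
Reagents that add atoms: tert-butyldimethylsilyl chloride, CC(C)(C)[Si](C)(C)Cl
Why: Selective silylation of the primary allylic alcohol over the hindered secondary bis-allylic alcohol at low temperature.

Step 10
Reactants: 16 (3R,4E)-6-(tert-butyldimethylsilyloxy)-5-iodohexa-1,4-dien-3-ol; 17 2-(bromomethyl)acrylic acid
Product: 18 (3R,4E)-6-(tert-butyldimethylsilyloxy)-5-iodohexa-1,4-dien-3-yl 2-(bromomethyl)acrylate
Conditions: 17 (1.3 equiv), DIC (1.4 equiv), DMAP (5 mol%), CH2Cl2, 0 °C
Reagents that add atoms: none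
Why: Steglich esterification under mild carbodiimide activation with only catalytic DMAP, so the allylic bromide is not displaced.

Step 11
Reactants: 18 (3R,4E)-6-(tert-butyldimethylsilyloxy)-5-iodohexa-1,4-dien-3-yl 2-(bromomethyl)acrylate
Product: 19 (R)-3-(bromomethyl)-5-[(E)-3-(tert-butyldimethylsilyloxy)-2-iodoprop-1-enyl]furan-2(5H)-one
Conditions: second-generation Grubbs catalyst (5 mol%), CH2Cl2 (0.01 M), 40 °C
Reagents that add atoms: none
Why: Ring-closing metathesis between the vinyl group and the acrylate alkene closes the butenolide with loss of ethene, while the trisubstituted iodoalkene and the allylic bromide do not engage and C6 is untouched.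

Step 12
Reactants: 7 (R)-3-[(tert-butyldimethylsilyloxy)methyl]hex-5-enal; 19 (R)-3-(bromomethyl)-5-[(E)-3-(tert-butyldimethylsilyloxy)-2-iodoprop-1-enyl]furan-2(5H)-one
Product: 21 (4S,5R)-4-[(1R,3R)-3-[(tert-butyldimethylsilyloxy)methyl]-1-hydroxyhex-5-enyl]-5-[(E)-3-(tert-butyldimethylsilyloxy)-2-iodoprop-1-enyl]-3-methylenedihydrofuran-2(3H)-one, via trimethylsilyl ether 20 (not isolated)
Conditions: CrCl2 (10 mol%, nickel-free grade), Mn powder (2 equiv), Me3SiCl (1.5 equiv), THF, 0 °C → rt, 19 (1.2 equiv) added over 4 h to 7; then aq. citric acid, THF, 0 °C, 15 min; chromatography removes the diastereomers that stem from the minor enantiomers of 7 and 19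
Reagents that add atoms: chlorotrimethylsilane, C[Si](C)(C)Cl (its silyl group stays only in 20)
Why: Proposed new method: chromium-catalysed γ-selective allylation of an aldehyde by a 5-substituted 3-(bromomethyl)butenolide (a catalytic Nozaki–Hiyama-type 2-(alkoxycarbonyl)allylation), in which two one-electron reductions by divalent chromium turn the allylic bromide into a primary allylchromium species whose ring-locked (E) geometry enforces a chair Zimmerman–Traxler transition state with the aldehyde chain equatorial and C–C bond formation at ring carbon C7 on the face anti to the C6 side chain, giving the trans lactone, the anti C7/C8 relationship and the exocyclic methylene in one event, after which Me3SiCl silylates the chromium alkoxide and Mn returns trivalent chromium to the divalent state; the closest known reactions are the stoichiometric zinc Barbier allylation of aldehydes with bromomethylbutenolides and the chromium-catalysed 2-(alkoxycarbonyl)allylation with acyclic 2-(bromomethyl)acrylates, neither of which has been shown under chromium catalysis for a butenolide carrying a stereocentre at C5.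

Step 13
Reactants: 21 (4S,5R)-4-[(1R,3R)-3-[(tert-butyldimethylsilyloxy)methyl]-1-hydroxyhex-5-enyl]-5-[(E)-3-(tert-butyldimethylsilyloxy)-2-iodoprop-1-enyl]-3-methylenedihydrofuran-2(3H)-one; 22 methacryloyl chloride
Product: 23 (1R,3R)-3-[(tert-butyldimethylsilyloxy)methyl]-1-[(2R,3S)-2-[(E)-3-(tert-butyldimethylsilyloxy)-2-iodoprop-1-enyl]-4-methylene-5-oxotetrahydrofuran-3-yl]hex-5-enyl methacrylate
Conditions: 22 (2 equiv), Et3N (3 equiv), DMAP (10 mol%), CH2Cl2, 0 °C
Reagents that add atoms: none
Why: DMAP-catalysed acylation of the only free hydroxyl, done before the basic coupling step so that translactonisation to the 8,12-olide is excluded.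

Step 14
Reactants: 23 (1R,3R)-3-[(tert-butyldimethylsilyloxy)methyl]-1-[(2R,3S)-2-[(E)-3-(tert-butyldimethylsilyloxy)-2-iodoprop-1-enyl]-4-methylene-5-oxotetrahydrofuran-3-yl]hex-5-enyl methacrylate
Product: 25 (3aS,4R,6R,10Z,11aS)-6,10-bis[(tert-butyldimethylsilyloxy)methyl]-3-methylene-2-oxo-2,3,3a,4,5,6,7,8,9,11a-decahydrocyclodeca[b]furan-4-yl methacrylate, via alkylborane 24 (not isolated)
Conditions: 9-BBN dimer (1.5 equiv B–H), THF, 0 °C → rt, 3 h; then added over 12 h to Pd(dppf)Cl2 (20 mol%), AsPh3 (40 mol%), Cs2CO3 (3 equiv), DMF/THF/H2O, final 1 mM, 45 °C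
Reagents that add atoms: 9-borabicyclo[3.3.1]nonane, B1C2CCCC1CCC2 (its boron stays only in 24)
Why: Intramolecular B-alkyl Suzuki–Miyaura coupling, in which 9-BBN hydroborates only the unconjugated terminal alkene (anti-Markovnikov) and oxidative addition of zerovalent palladium into the C–I bond, base-assisted transmetalation and reductive elimination form C3–C4 with retention of alkene geometry, closing the ten-membered ring at high dilution.

Step 15
Reactants: 25 (3aS,4R,6R,10Z,11aS)-6,10-bis[(tert-butyldimethylsilyloxy)methyl]-3-methylene-2-oxo-2,3,3a,4,5,6,7,8,9,11a-decahydrocyclodeca[b]furan-4-yl methacrylate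
Product: 26 (3aS,4R,6R,10Z,11aS)-6,10-bis(hydroxymethyl)-3-methylene-2-oxo-2,3,3a,4,5,6,7,8,9,11a-decahydrocyclodeca[b]furan-4-yl methacrylate
Conditions: HF·pyridine, pyridine, THF, 0 °C → rt
Reagents that add atoms: none
Why: Fluoride-mediated cleavage of both primary silyl ethers under buffered acidic conditions that leave the methacrylate, the α-methylene lactone and all four stereocentres untouched.

**Compound list**

1 | methyl 4-oxobutanoate | COC(=O)CCC=O | starting material
2 | allyltrimethylsilane | C=CC[Si](C)(C)C | starting material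
3 | methyl (R)-3-formylhex-5-enoate | COC(=O)C[C@H](C=O)CC=C | intermediate
4 | methyl (R)-3-(hydroxymethyl)hex-5-enoate | COC(=O)C[C@H](CO)CC=C | intermediate
5 | methyl (R)-3-[(tert-butyldimethylsilyloxy)methyl]hex-5-enoate | COC(=O)C[C@H](CO[Si](C)(C)C(C)(C)C)CC=C | intermediate
6 | (R)-3-[(tert-butyldimethylsilyloxy)methyl]hex-5-en-1-ol | OCC[C@H](CO[Si](C)(C)C(C)(C)C)CC=C | intermediate
7 | (R)-3-[(tert-butyldimethylsilyloxy)methyl]hex-5-enal | O=CC[C@H](CO[Si](C)(C)C(C)(C)C)CC=C | intermediate
8 | acrolein | C=CC=O | starting material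
9 | methyl propiolate | C#CC(=O)OC | starting material
10 | methyl 3-(methylzincio)prop-2-ynoate | C[Zn]C#CC(=O)OC | intermediate
11 | methyl (R)-4-hydroxyhex-5-en-2-ynoate | COC(=O)C#C[C@H](O)C=C | intermediate
12 | methyl (2E,4R)-4-hydroxy-2-(tributylstannyl)hexa-2,5-dienoate | CCCC[Sn](CCCC)(CCCC)C(/C(=O)OC)=C/[C@H](O)C=C | intermediate
13 | methyl (2E,4R)-4-hydroxy-2-iodohexa-2,5-dienoate | IC(/C(=O)OC)=C/[C@H](O)C=C | intermediate
14 | (R)-3-iodo-5-vinylfuran-2(5H)-one | IC1=C[C@@H](C=C)OC1=O | intermediate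
15 | (2E,4R)-2-iodohexa-2,5-diene-1,4-diol | IC(/CO)=C/[C@H](O)C=C | intermediate
16 | (3R,4E)-6-(tert-butyldimethylsilyloxy)-5-iodohexa-1,4-dien-3-ol | IC(/CO[Si](C)(C)C(C)(C)C)=C/[C@H](O)C=C | intermediate
17 | 2-(bromomethyl)acrylic acid | C=C(CBr)C(=O)O | starting material
18 | (3R,4E)-6-(tert-butyldimethylsilyloxy)-5-iodohexa-1,4-dien-3-yl 2-(bromomethyl)acrylate | IC(/CO[Si](C)(C)C(C)(C)C)=C/[C@H](OC(=O)C(=C)CBr)C=C | intermediate
19 | (R)-3-(bromomethyl)-5-[(E)-3-(tert-butyldimethylsilyloxy)-2-iodoprop-1-enyl]furan-2(5H)-one | IC(/CO[Si](C)(C)C(C)(C)C)=C/[C@@H]1OC(=O)C(CBr)=C1 | intermediate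
20 | (4R,5R)-4-[(1R,3R)-3-[(tert-butyldimethylsilyloxy)methyl]-1-(trimethylsilyloxy)hex-5-enyl]-5-[(E)-3-(tert-butyldimethylsilyloxy)-2-iodoprop-1-enyl]-3-methylenedihydrofuran-2(3H)-one (trimethylsilyl ether of 21) | IC(/CO[Si](C)(C)C(C)(C)C)=C/[C@@H]1OC(=O)C(=C)[C@H]1[C@H](O[Si](C)(C)C)C[C@H](CO[Si](C)(C)C(C)(C)C)CC=C | intermediate
21 | (4S,5R)-4-[(1R,3R)-3-[(tert-butyldimethylsilyloxy)methyl]-1-hydroxyhex-5-enyl]-5-[(E)-3-(tert-butyldimethylsilyloxy)-2-iodoprop-1-enyl]-3-methylenedihydrofuran-2(3H)-one | IC(/CO[Si](C)(C)C(C)(C)C)=C/[C@@H]1OC(=O)C(=C)[C@H]1[C@H](O)C[C@H](CO[Si](C)(C)C(C)(C)C)CC=C | intermediate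
22 | methacryloyl chloride | CC(=C)C(Cl)=O | starting material
23 | (1R,3R)-3-[(tert-butyldimethylsilyloxy)methyl]-1-[(2R,3S)-2-[(E)-3-(tert-butyldimethylsilyloxy)-2-iodoprop-1-enyl]-4-methylene-5-oxotetrahydrofuran-3-yl]hex-5-enyl methacrylate | IC(/CO[Si](C)(C)C(C)(C)C)=C/[C@@H]1OC(=O)C(=C)[C@H]1[C@H](OC(=O)C(C)=C)C[C@H](CO[Si](C)(C)C(C)(C)C)CC=C | intermediate
24 | (1R,3R)-6-(9-borabicyclo[3.3.1]nonan-9-yl)-3-[(tert-butyldimethylsilyloxy)methyl]-1-[(2R,3S)-2-[(E)-3-(tert-butyldimethylsilyloxy)-2-iodoprop-1-enyl]-4-methylene-5-oxotetrahydrofuran-3-yl]hexyl methacrylate | IC(/CO[Si](C)(C)C(C)(C)C)=C/[C@@H]1OC(=O)C(=C)[C@H]1[C@H](OC(=O)C(C)=C)C[C@H](CO[Si](C)(C)C(C)(C)C)CCCB2C3CCCC2CCC3 | intermediate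
25 | (3aS,4R,6R,10Z,11aS)-6,10-bis[(tert-butyldimethylsilyloxy)methyl]-3-methylene-2-oxo-2,3,3a,4,5,6,7,8,9,11a-decahydrocyclodeca[b]furan-4-yl methacrylate | C=C(C)C(=O)O[C@@H]1C[C@H](CO[Si](C)(C)C(C)(C)C)CCC/C(CO[Si](C)(C)C(C)(C)C)=C/[C@@H]2OC(=O)C(=C)[C@H]21 | intermediate
26 | (3aS,4R,6R,10Z,11aS)-6,10-bis(hydroxymethyl)-3-methylene-2-oxo-2,3,3a,4,5,6,7,8,9,11a-decahydrocyclodeca[b]furan-4-yl methacrylate (CNP0256084.5) | C=C(C)C(=O)O[C@@H]1C[C@H](CO)CCC/C(CO)=C/[C@@H]2OC(=O)C(=C)[C@H]21 | target

**Step count and sequence**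

Total step count: 15. Longest linear sequence: 10 steps (steps 6–15). The second branch (steps 1–5) joins at step 12.

**Steps most likely to fail**

Step 6 (enantioselective alkynylation of acrolein). Acrolein is small and polymerisable, so yield and ee may fall short.

Step 12 (the proposed chromium-catalysed butenolide allylation). Catalyst turnover or the γ/anti selectivity may fail on this substrate class. The fallback sets out from 7 and 19 and returns at 21. It abandons transition-metal catalysis for the known stoichiometric zinc Barbier coupling of bromomethylbutenolides with aldehydes (activated Zn dust, THF/saturated aq. NH4Cl, 0 °C → rt), an aqueous, ligand-free organozinc process that relies on substrate control alone. It gives 21 directly, so no compound outside the list is made (F0).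

Step 14 (hydroboration and ten-membered ring closure). Risks are competing hydroboration of the conjugated alkenes, base sensitivity of the enoates, and oligomerisation in place of ring closure. The fallback sets out from 5 and 16 and returns at 25. It reverses the order of the two C–C couplings, so the Suzuki reaction becomes intermolecular and the ring is closed at C7–C8.
- 9-BBN hydroboration of 5 gives methyl (R)-6-(9-borabicyclo[3.3.1]nonan-9-yl)-3-[(tert-butyldimethylsilyloxy)methyl]hexanoate F1.
- Coupling of this borane with 16 (Pd(dppf)Cl2, AsPh3, Cs2CO3, DMF/THF/H2O, rt) gives methyl (3R,7Z,9R)-3,7-bis[(tert-butyldimethylsilyloxy)methyl]-9-hydroxyundeca-7,10-dienoate F2.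
- i-Bu2AlH (2.2 equiv, CH2Cl2, −78 °C) gives (3R,7Z,9R)-3,7-bis[(tert-butyldimethylsilyloxy)methyl]-9-hydroxyundeca-7,10-dienal F3.
- Esterification with 17 (DIC, catalytic DMAP, 0 °C) gives (3R,4Z,9R)-5,9-bis[(tert-butyldimethylsilyloxy)methyl]-11-oxoundeca-1,4-dien-3-yl 2-(bromomethyl)acrylate F4.
- Ring-closing metathesis (second-generation Grubbs catalyst, CH2Cl2, 40 °C) gives (3R,7Z)-8-[(2S)-4-(bromomethyl)-5-oxo-2,5-dihydrofuran-2-yl]-3,7-bis[(tert-butyldimethylsilyloxy)methyl]oct-7-enal F5.
- Intramolecular zinc Barbier allylation (Zn dust, THF/aq. NH4Cl, slow addition, 2 mM) closes the ring to (3aS,4R,6R,10Z,11aS)-6,10-bis[(tert-butyldimethylsilyloxy)methyl]-4-hydroxy-3-methylene-3a,4,5,6,7,8,9,11a-octahydrocyclodeca[b]furan-2(3H)-one F6. The C7/C8 outcome of this transannular variant is less certain than in the intermolecular coupling.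
- Acylation with 22 (Et3N, DMAP) then gives 25.

**Further compounds**

F0 | step 12 | none | none
F1 | step 14 | methyl (R)-6-(9-borabicyclo[3.3.1]nonan-9-yl)-3-[(tert-butyldimethylsilyloxy)methyl]hexanoate | COC(=O)C[C@H](CO[Si](C)(C)C(C)(C)C)CCCB1C2CCCC1CCC2
F2 | step 14 | methyl (3R,7Z,9R)-3,7-bis[(tert-butyldimethylsilyloxy)methyl]-9-hydroxyundeca-7,10-dienoate | COC(=O)C[C@H](CO[Si](C)(C)C(C)(C)C)CCC/C(CO[Si](C)(C)C(C)(C)C)=C/[C@H](O)C=C
F3 | step 14 | (3R,7Z,9R)-3,7-bis[(tert-butyldimethylsilyloxy)methyl]-9-hydroxyundeca-7,10-dienal | O=CC[C@H](CO[Si](C)(C)C(C)(C)C)CCC/C(CO[Si](C)(C)C(C)(C)C)=C/[C@H](O)C=C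
F4 | step 14 | (3R,4Z,9R)-5,9-bis[(tert-butyldimethylsilyloxy)methyl]-11-oxoundeca-1,4-dien-3-yl 2-(bromomethyl)acrylate | O=CC[C@H](CO[Si](C)(C)C(C)(C)C)CCC/C(CO[Si](C)(C)C(C)(C)C)=C/[C@H](OC(=O)C(=C)CBr)C=C
F5 | step 14 | (3R,7Z)-8-[(2S)-4-(bromomethyl)-5-oxo-2,5-dihydrofuran-2-yl]-3,7-bis[(tert-butyldimethylsilyloxy)methyl]oct-7-enal | O=CC[C@H](CO[Si](C)(C)C(C)(C)C)CCC/C(CO[Si](C)(C)C(C)(C)C)=C/[C@@H]1OC(=O)C(CBr)=C1
F6 | step 14 | (3aS,4R,6R,10Z,11aS)-6,10-bis[(tert-butyldimethylsilyloxy)methyl]-4-hydroxy-3-methylene-3a,4,5,6,7,8,9,11a-octahydrocyclodeca[b]furan-2(3H)-one | O[C@@H]1C[C@H](CO[Si](C)(C)C(C)(C)C)CCC/C(CO[Si](C)(C)C(C)(C)C)=C/[C@@H]2OC(=O)C(=C)[C@H]21
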